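**Retrosynthetic overview**
- The strategy rests on the fully substituted 1,4-benzoquinone ring: C1(=O), C2(OMe), C3(indol-3-yl), C4(=O), C5(prenyl), C6(indol-3-yl). The last operations are hydroquinone oxidation and N-desilylation.
- The ring bond C4–C5 is disconnected. C1–C4 come from a 4-hydroxycyclobutenone and C5–C6 from an alkenyl group on the carbinol carbon C1.
- The C1–C6 bond comes from adding an α-indolyl alkenyllithium (Shapiro reaction of prenylated 3-acetylindole) to the carbonyl next to C–OMe of 3-methoxy-4-indolylcyclobutenedione.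
- The cyclobutenedione comes from dimethyl squarate and 3-lithio-1-(triisopropylsilyl)indole.
- Ring order: the four-membered ring and both indoles are bought; the six-membered ring is the only ring formed, in the thermolysis.

Key step: step 8

Assumption (chemistry): the carbinol stereocentres of the cyclobutenone intermediates are racemic (one enantiomer drawn). The trisubstituted alkene of the alkenyl unit is drawn with the geometry expected from the Shapiro reaction. Neither element survives the key step.

**Route**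

Step 1
Reactants: 1 indole
Product: 2 1-(triisopropylsilyl)indole
Conditions: NaH, THF, 0 °C; TIPSCl, 0 °C to rt
Reagents that add atoms: triisopropylsilyl chloride (TIPSCl), CC(C)[Si](Cl)(C(C)C)C(C)C
Why: Deprotonation of the indole N–H by NaH and attack of the indolide on silicon give the N-silylindole (N-silylation), whose bulky group later shields C2 and stabilises the 3-lithio species.

Step 2
Reactants: 2 1-(triisopropylsilyl)indole
Product: 3 3-bromo-1-(triisopropylsilyl)indole
Conditions: NBS, THF, -78 °C to rt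
Reagents that add atoms: N-bromosuccinimide (NBS), O=C1CCC(=O)N1Br
Why: Electrophilic aromatic bromination of the N-silylindole occurs at C3, its most nucleophilic position, while the triisopropylsilyl group shields C2 and the nitrogen.

Step 3
Reactants: 3 3-bromo-1-(triisopropylsilyl)indole; 4 dimethyl squarate
Product: 8 3-methoxy-4-[1-(triisopropylsilyl)indol-3-yl]cyclobut-3-ene-1,2-dione, via 3-lithio-1-(triisopropylsilyl)indole 5 (not isolated), via squarate adduct lithium alkoxide 6 (not isolated), via adduct trifluoroacetate 7 (not isolated)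
Conditions: t-BuLi (2 equiv), THF, -78 °C; cannulate into 4, THF, -78 °C; (CF3CO)2O, -78 °C; aq NH4Cl, -78 °C to rt
Reagents that add atoms: water, O
Why: Bromine–lithium exchange gives the stable 3-lithioindole 5, which undergoes 1,2-addition to one carbonyl of 4; trifluoroacetylation of alkoxide 6 and hydrolysis of ester 7 with allylic transposition expel trifluoroacetate and methanol, so that water supplies the new carbonyl oxygen (the known squarate to 3-alkoxy-4-arylcyclobutenedione sequence).

Step 4
Reactants: 9 3-acetylindole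
Product: 10 3-acetyl-1-(triisopropylsilyl)indole
Conditions: NaH, THF, 0 °C; TIPSCl, 0 °C to rt
Reagents that add atoms: triisopropylsilyl chloride (TIPSCl), CC(C)[Si](Cl)(C(C)C)C(C)C
Why: N-silylation of the sodium salt of the 3-acylindole masks the acidic N–H ahead of the enolate and organolithium steps.

Step 5
Reactants: 10 3-acetyl-1-(triisopropylsilyl)indole; 11 prenyl bromide (1-bromo-3-methylbut-2-ene)
Product: 13 5-methyl-1-[1-(triisopropylsilyl)indol-3-yl]hex-4-en-1-one, via lithium enolate 12 (not isolated)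
Conditions: LiN(i-Pr)2, THF, -78 °C; 11, DMPU, -78 to -20 °C
Reagents that add atoms: none
Why: Kinetic deprotonation of the methyl ketone gives lithium enolate 12, whose SN2 C-alkylation by the allylic bromide installs the 3-methylbut-2-enyl group (enolate alkylation), with low temperature and a slight excess of enolate limiting dialkylation.

Step 6
Reactants: 13 5-methyl-1-[1-(triisopropylsilyl)indol-3-yl]hex-4-en-1-one
Product: 14 N'-[(1E)-5-methyl-1-[1-(triisopropylsilyl)indol-3-yl]hex-4-en-1-ylidene]-2,4,6-triisopropylbenzenesulfonohydrazide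
Conditions: TrisNHNH2, TsOH·H2O (cat.), 4 Å MS, THF, rt
Reagents that add atoms: 2,4,6-triisopropylbenzenesulfonohydrazide (TrisNHNH2), CC(C)c1cc(C(C)C)c(S(=O)(=O)NN)c(C(C)C)c1
Why: Acid-catalysed condensation of the ketone with the arylsulfonylhydrazide gives the sulfonylhydrazone (hydrazone formation), expected mainly as the E isomer with the sulfonamide nitrogen syn to the α-methylene.

Step 7
Reactants: 14 the trisylhydrazone of step 6; 8 3-methoxy-4-[1-(triisopropylsilyl)indol-3-yl]cyclobut-3-ene-1,2-dione
Product: 16 4-hydroxy-3-methoxy-4-[(1E)-5-methyl-1-[1-(triisopropylsilyl)indol-3-yl]hexa-1,4-dien-1-yl]-2-[1-(triisopropylsilyl)indol-3-yl]cyclobut-2-en-1-one (racemic), via alkenyllithium 15 (not isolated)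
Conditions: n-BuLi (2.05 equiv per 14), THF, -78 °C then 0 °C until N2 evolution ends; recool to -78 °C, add 8 (0.8 equiv) in THF; aq NH4Cl, -78 °C
Reagents that add atoms: none
Why: Shapiro reaction, in which double deprotonation (N–H and syn α-CH2) and loss of sulfinate and N2 give alkenyllithium 15, followed by 1,2-addition to the carbonyl of 8 next to the methoxy-bearing carbon, the other carbonyl being a deactivated vinylogous ester flanked by the bulky indolyl group; the carbinol centre forms as a racemate and is erased in step 8.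

Step 8
Reactants: 16 the 4-alkenyl-4-hydroxycyclobutenone of step 7
Product: 19 2-methoxy-5-(3-methylbut-2-enyl)-3,6-bis[1-(triisopropylsilyl)indol-3-yl]benzene-1,4-diol, via dienylketene 17 (not isolated), via cyclohexadienone 18 (not isolated)
Conditions: PhMe (degassed), 110 °C, Ar
Reagents that add atoms: none
Why: Heating triggers thermal conrotatory four-electron opening of the cyclobutenone, which breaks the bond between the carbonyl carbon (C4 of the target) and the carbinol carbon (C1) to give dienylketene 17; the donor hydroxyl rotates outward, so the alkenyl arm is turned toward the ketene carbon. Disrotatory six-electron electrocyclisation then joins the ketene carbon C4 to the alkene CH terminus C5, closing the six-membered carbocycle as cyclohexadienone 18, and a proton shift from C5 to oxygen aromatises it to hydroquinone 19. The closest known reaction type is the Moore thermal ring expansion of squarate-derived 4-alkenyl-4-hydroxycyclobutenones to hydroquinones. No stereocentre is created, since the carbinol centre and alkene geometry of 16 and the sp3 centre of 18 are all erased. The selectivities needed are outward rotation of the hydroxyl, secured by donation of its lone pair into the breaking σ bond, and closure on C5, the only carbon placed six atoms from the ketene carbon; its single hydrogen allows direct aromatisation.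

Step 9
Reactants: 19 the hydroquinone of step 8
Product: 20 2-methoxy-5-(3-methylbut-2-enyl)-3,6-bis[1-(triisopropylsilyl)indol-3-yl]cyclohexa-2,5-diene-1,4-dione
Conditions: Ag2O, K2CO3, Et2O, rt
Reagents that add atoms: none
Why: Two-electron oxidation of the hydroquinone to the 1,4-benzoquinone by Ag2O under mild, non-acidic conditions should leave the N-silylindoles and the prenyl alkene untouched (hydroquinone oxidation).

Step 10
Reactants: 20 the bis-silylated quinone of step 9
Product: 21 2-methoxy-3,6-di(1H-indol-3-yl)-5-(3-methylbut-2-enyl)cyclohexa-2,5-diene-1,4-dione (target)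
Conditions: Bu4NF, AcOH, THF, 0 °C
Reagents that add atoms: none
Why: Fluoride attacks silicon and frees both indole nitrogens (N-desilylation), the quinone-conjugated indolide being a good leaving group, while acetic acid buffering keeps hydroxide or fluoride from displacing the C2 methoxy group.

**Compound list**

1 | indole | c1ccc2[nH]ccc2c1 | starting material
2 | 1-(triisopropylsilyl)indole | CC(C)[Si](C(C)C)(C(C)C)n1ccc2ccccc12 | intermediate
3 | 3-bromo-1-(triisopropylsilyl)indole | CC(C)[Si](C(C)C)(C(C)C)n1cc(Br)c2ccccc12 | intermediate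
4 | dimethyl squarate (3,4-dimethoxycyclobut-3-ene-1,2-dione) | COC1=C(OC)C(=O)C1=O | starting material
5 | 3-lithio-1-(triisopropylsilyl)indole (not isolated) | [Li]c1cn([Si](C(C)C)(C(C)C)C(C)C)c2ccccc12 | intermediate
6 | lithium 2,3-dimethoxy-4-oxo-1-[1-(triisopropylsilyl)indol-3-yl]cyclobut-2-en-1-olate (racemic, one enantiomer drawn; not isolated) | [Li]O[C@]1(c2cn([Si](C(C)C)(C(C)C)C(C)C)c3ccccc23)C(OC)=C(OC)C1=O | intermediate
7 | 2,3-dimethoxy-4-oxo-1-[1-(triisopropylsilyl)indol-3-yl]cyclobut-2-en-1-yl trifluoroacetate (racemic, one enantiomer drawn; not isolated) | O=C(O[C@]1(c2cn([Si](C(C)C)(C(C)C)C(C)C)c3ccccc23)C(OC)=C(OC)C1=O)C(F)(F)F | intermediate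
8 | 3-methoxy-4-[1-(triisopropylsilyl)indol-3-yl]cyclobut-3-ene-1,2-dione | COC1=C(c2cn([Si](C(C)C)(C(C)C)C(C)C)c3ccccc23)C(=O)C1=O | intermediate
9 | 3-acetylindole | CC(=O)c1c[nH]c2ccccc12 | starting material
10 | 3-acetyl-1-(triisopropylsilyl)indole | CC(=O)c1cn([Si](C(C)C)(C(C)C)C(C)C)c2ccccc12 | intermediate
11 | prenyl bromide (1-bromo-3-methylbut-2-ene) | CC(C)=CCBr | starting material
12 | lithium 1-[1-(triisopropylsilyl)indol-3-yl]ethen-1-olate (not isolated) | [Li]OC(=C)c1cn([Si](C(C)C)(C(C)C)C(C)C)c2ccccc12 | intermediate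
13 | 5-methyl-1-[1-(triisopropylsilyl)indol-3-yl]hex-4-en-1-one | CC(C)=CCCC(=O)c1cn([Si](C(C)C)(C(C)C)C(C)C)c2ccccc12 | intermediate
14 | N'-[(1E)-5-methyl-1-[1-(triisopropylsilyl)indol-3-yl]hex-4-en-1-ylidene]-2,4,6-triisopropylbenzenesulfonohydrazide | CC(C)=CCC/C(=N\NS(=O)(=O)c1c(C(C)C)cc(C(C)C)cc1C(C)C)c1cn([Si](C(C)C)(C(C)C)C(C)C)c2ccccc12 | intermediate
15 | [(1Z)-5-methyl-1-[1-(triisopropylsilyl)indol-3-yl]hexa-1,4-dien-1-yl]lithium (not isolated) | [Li]/C(=C/CC=C(C)C)c1cn([Si](C(C)C)(C(C)C)C(C)C)c2ccccc12 | intermediate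
16 | 4-hydroxy-3-methoxy-4-[(1E)-5-methyl-1-[1-(triisopropylsilyl)indol-3-yl]hexa-1,4-dien-1-yl]-2-[1-(triisopropylsilyl)indol-3-yl]cyclobut-2-en-1-one (racemic, one enantiomer drawn) | O=C1C(c2cn([Si](C(C)C)(C(C)C)C(C)C)c3ccccc23)=C(OC)[C@@]1(O)/C(=C/CC=C(C)C)c1cn([Si](C(C)C)(C(C)C)C(C)C)c2ccccc12 | intermediate
17 | dienylketene: 4-hydroxy-3-methoxy-9-methyl-2,5-bis[1-(triisopropylsilyl)indol-3-yl]deca-1,3,5,8-tetraen-1-one, hydroxyl cis to methoxy, alkenyl arm cis to the ketene-bearing carbon (not isolated) | O=C=C(c1cn([Si](C(C)C)(C(C)C)C(C)C)c2ccccc12)/C(OC)=C(O)\C(=C\CC=C(C)C)c1cn([Si](C(C)C)(C(C)C)C(C)C)c2ccccc12 | intermediate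
18 | 4-hydroxy-3-methoxy-6-(3-methylbut-2-enyl)-2,5-bis[1-(triisopropylsilyl)indol-3-yl]cyclohexa-2,4-dien-1-one (racemic, one enantiomer drawn; not isolated) | O=C1C(c2cn([Si](C(C)C)(C(C)C)C(C)C)c3ccccc23)=C(OC)C(O)=C(c2cn([Si](C(C)C)(C(C)C)C(C)C)c3ccccc23)[C@@H]1CC=C(C)C | intermediate
19 | 2-methoxy-5-(3-methylbut-2-enyl)-3,6-bis[1-(triisopropylsilyl)indol-3-yl]benzene-1,4-diol | COc1c(O)c(-c2cn([Si](C(C)C)(C(C)C)C(C)C)c3ccccc23)c(CC=C(C)C)c(O)c1-c1cn([Si](C(C)C)(C(C)C)C(C)C)c2ccccc12 | intermediate
20 | 2-methoxy-5-(3-methylbut-2-enyl)-3,6-bis[1-(triisopropylsilyl)indol-3-yl]cyclohexa-2,5-diene-1,4-dione | COC1=C(c2cn([Si](C(C)C)(C(C)C)C(C)C)c3ccccc23)C(=O)C(CC=C(C)C)=C(c2cn([Si](C(C)C)(C(C)C)C(C)C)c3ccccc23)C1=O | intermediate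
21 | 2-methoxy-3,6-di(1H-indol-3-yl)-5-(3-methylbut-2-enyl)cyclohexa-2,5-diene-1,4-dione | COC1=C(c2c[nH]c3ccccc23)C(=O)C(CC=C(C)C)=C(c2c[nH]c3ccccc23)C1=O | target

**Summary**

Total step count: 10. Longest linear sequence: 7 steps (steps 4, 5, 6, 7, 8, 9, 10 from 3-acetylindole; the branch from indole through steps 1, 2, 3 is equally long).

**Steps most likely to fail**

1. Step 7. The alkenyllithium may be quenched by proton transfer from the doubly allylic methylene. Electron donation from the N-silylindole into the carbonyl next to C–OMe may also narrow the reactivity gap between the two carbonyls, so that addition at the vinylogous-ester carbonyl competes. The fallback sets out from 8 and replaces the silyl group on the cyclobutenedione indole by an electron-withdrawing carbamate.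
   - Bu4NF/AcOH in THF at 0 °C should give 3-(1H-indol-3-yl)-4-methoxycyclobut-3-ene-1,2-dione F1.
   - Boc2O with catalytic DMAP in MeCN should give tert-butyl 3-(2-methoxy-3,4-dioxocyclobut-1-en-1-yl)indole-1-carboxylate F2, in which the indole is a much weaker donor.
   - Addition of 15 at -78 °C should then give the mixed N-Boc/N-silyl 4-alkenyl-4-hydroxycyclobutenone F3.
   - Thermolysis in PhMe at 110 °C should give the mixed-protected hydroquinone F4, and Ag2O/K2CO3 the mixed-protected quinone F5.
   - NaOMe in MeOH/THF at 0 °C to rt should cleave both N-groups (methoxide exchange at C2 is degenerate), and the sequence comes back to the route at 21.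

2. Step 8. Inward rotation of the hydroxyl would allow lactonisation onto the ketene (butenolide formation). Crowding around the alkenyl terminus may also slow the six-electron closure enough for the free hydroquinone to decompose. The fallback sets out from 16.
   - Me3SiCl, Et3N and catalytic DMAP in CH2Cl2 should give the trimethylsilyl ether of the carbinol, F6, which cannot lactonise.
   - Thermolysis of F6 in PhMe or p-xylene at 110–138 °C (the known silyl ether variant of the ring expansion) should give the mono-silylated hydroquinone, 4-(trimethylsilyloxy)phenol F7, by ring opening, electrocyclisation and hydrogen shift.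
   - AcOH/THF/H2O at rt should remove the aryl silyl ether, and the sequence comes back to the route at 19.

3. Step 6. Condensation at the poorly electrophilic carbonyl (a vinylogous amide) may stall, and the acid catalyst may remove the N-silyl group. The fallback sets out from 13 and avoids both the hydrazone and the Shapiro reaction.
   - KN(SiMe3)2 and PhNTf2 in THF at -78 °C should give the (Z)-enol triflate F8.
   - The zerovalent palladium complex Pd(PPh3)4 with Me3SnSnMe3 and LiCl in dioxane at 80 °C should give the (Z)-alkenyltrimethylstannane F9.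
   - MeLi in THF at -78 °C should give the (E)-alkenyllithium F10 by tin–lithium exchange.
   - Addition of F10 to 8 at -78 °C should give the (Z)-alkene isomer of the carbinol, F11.
   - Heating F11 under the conditions of step 8 should converge on the same hydroquinone, and the sequence comes back to the route at 19.

**Further compounds**

F1 | step 7 | 3-(1H-indol-3-yl)-4-methoxycyclobut-3-ene-1,2-dione | COC1=C(c2c[nH]c3ccccc23)C(=O)C1=O
F2 | step 7 | tert-butyl 3-(2-methoxy-3,4-dioxocyclobut-1-en-1-yl)indole-1-carboxylate | COC1=C(c2cn(C(=O)OC(C)(C)C)c3ccccc23)C(=O)C1=O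
F3 | step 7 | tert-butyl 3-[3-hydroxy-2-methoxy-3-[(1E)-5-methyl-1-[1-(triisopropylsilyl)indol-3-yl]hexa-1,4-dien-1-yl]-4-oxocyclobut-1-en-1-yl]indole-1-carboxylate (racemic, one enantiomer drawn) | O=C1C(c2cn(C(=O)OC(C)(C)C)c3ccccc23)=C(OC)[C@@]1(O)/C(=C/CC=C(C)C)c1cn([Si](C(C)C)(C(C)C)C(C)C)c2ccccc12
F4 | step 7 | tert-butyl 3-[2,5-dihydroxy-6-methoxy-3-(3-methylbut-2-enyl)-4-[1-(triisopropylsilyl)indol-3-yl]phenyl]indole-1-carboxylate | COc1c(O)c(-c2cn([Si](C(C)C)(C(C)C)C(C)C)c3ccccc23)c(CC=C(C)C)c(O)c1-c1cn(C(=O)OC(C)(C)C)c2ccccc12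
F5 | step 7 | tert-butyl 3-[2-methoxy-5-(3-methylbut-2-enyl)-3,6-dioxo-4-[1-(triisopropylsilyl)indol-3-yl]cyclohexa-1,4-dien-1-yl]indole-1-carboxylate | COC1=C(c2cn(C(=O)OC(C)(C)C)c3ccccc23)C(=O)C(CC=C(C)C)=C(c2cn([Si](C(C)C)(C(C)C)C(C)C)c3ccccc23)C1=O
F6 | step 8 | 3-methoxy-4-[(1E)-5-methyl-1-[1-(triisopropylsilyl)indol-3-yl]hexa-1,4-dien-1-yl]-2-[1-(triisopropylsilyl)indol-3-yl]-4-(trimethylsilyloxy)cyclobut-2-en-1-one (racemic, one enantiomer drawn) | O=C1C(c2cn([Si](C(C)C)(C(C)C)C(C)C)c3ccccc23)=C(OC)[C@@]1(O[Si](C)(C)C)/C(=C/CC=C(C)C)c1cn([Si](C(C)C)(C(C)C)C(C)C)c2ccccc12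
F7 | step 8 | 3-methoxy-6-(3-methylbut-2-enyl)-2,5-bis[1-(triisopropylsilyl)indol-3-yl]-4-(trimethylsilyloxy)phenol | COc1c(O[Si](C)(C)C)c(-c2cn([Si](C(C)C)(C(C)C)C(C)C)c3ccccc23)c(CC=C(C)C)c(O)c1-c1cn([Si](C(C)C)(C(C)C)C(C)C)c2ccccc12
F8 | step 6 | (1Z)-5-methyl-1-[1-(triisopropylsilyl)indol-3-yl]hexa-1,4-dien-1-yl trifluoromethanesulfonate | CC(C)=CC/C=C(\OS(=O)(=O)C(F)(F)F)c1cn([Si](C(C)C)(C(C)C)C(C)C)c2ccccc12
F9 | step 6 | trimethyl[(1Z)-5-methyl-1-[1-(triisopropylsilyl)indol-3-yl]hexa-1,4-dien-1-yl]stannane | CC(C)=CC/C=C(\[Sn](C)(C)C)c1cn([Si](C(C)C)(C(C)C)C(C)C)c2ccccc12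
F10 | step 6 | [(1E)-5-methyl-1-[1-(triisopropylsilyl)indol-3-yl]hexa-1,4-dien-1-yl]lithium | [Li]/C(=C\CC=C(C)C)c1cn([Si](C(C)C)(C(C)C)C(C)C)c2ccccc12
F11 | step 6 | 4-hydroxy-3-methoxy-4-[(1Z)-5-methyl-1-[1-(triisopropylsilyl)indol-3-yl]hexa-1,4-dien-1-yl]-2-[1-(triisopropylsilyl)indol-3-yl]cyclobut-2-en-1-one (racemic, one enantiomer drawn) | O=C1C(c2cn([Si](C(C)C)(C(C)C)C(C)C)c3ccccc23)=C(OC)[C@@]1(O)/C(=C\CC=C(C)C)c1cn([Si](C(C)C)(C(C)C)C(C)C)c2ccccc12
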